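**Retrosynthetic overview**

1. Target 19 ⇐ 15 by one hydrogenolysis (two O-benzyl groups, one N-Cbz group) with reductive N-methylation; 15 ⇐ chromone 13 + boronic acid 14 by asymmetric conjugate addition, which attaches ring B and sets C2.
2. 13 ⇐ alkenyl carbamate 11: the piperidine (ring D) is closed at its N–C2' bond by a chiral Brønsted acid catalysed, stereoconvergent aza-Michael addition of the carbamate N–H to an ortho-quinone methide made by protonating the alkenyl side chain.
3. Feature used: C2' is a benzylic carbon on C6 of ring A, flanked by the C5 hydroxyl (chelated to the C4 carbonyl) and the C7 oxygen and para to the ring oxygen O1. This ortho-hydroxybenzylamine is the adduct of an amine and an ortho-quinone methide.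
4. 11 ⇐ 6-iodochromone 5 + alkenylboronate 10 (Suzuki–Miyaura); 5 ⇐ 5,7-dihydroxychromone 1 by 7-O-benzylation and 5-OH-directed C6 iodination; 10 ⇐ pent-4-yn-1-amine 6.
5. Ring order: rings A and C are bought as the chromone, ring D is closed in step 6, and ring C is brought to the flavanone level when ring B is attached in step 7.

Key step: step 6

Assumption: the sense of induction written for the chiral acid in step 6 and for the PyOx ligand in step 7 rests on analogy; if a first run shows the opposite sense, the mirror-image catalyst is used and nothing else changes.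

**Route**

Step 1
Reactants: 1 5,7-dihydroxy-4H-chromen-4-one; 2 benzyl bromide
Product: 3 7-(benzyloxy)-5-hydroxy-4H-chromen-4-one
Conditions: K2CO3 (1.2 equiv), acetone, reflux
Reagents that add atoms: benzyl bromide (2), BrCc1ccccc1
Why: Williamson etherification should be selective for the acidic, non-chelated 7-OH because the 5-OH is locked in a hydrogen bond to the C4 carbonyl.

Step 2
Reactants: 3 7-(benzyloxy)-5-hydroxy-4H-chromen-4-one; 4 benzyltrimethylammonium dichloroiodate
Product: 5 7-(benzyloxy)-5-hydroxy-6-iodo-4H-chromen-4-one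
Conditions: BnMe3N·ICl2 (1.05 equiv), CaCO3, CH2Cl2–MeOH, rt
Reagents that add atoms: benzyltrimethylammonium dichloroiodate (4), C[N+](C)(C)Cc1ccccc1.Cl[I-]Cl
Why: Phenol-directed electrophilic aromatic iodination with the dichloroiodate salt should go ortho to the free 5-OH, that is to C6, as is known for 5-hydroxy-7-alkoxyflavones, while CaCO3 takes up the HCl.

Step 3
Reactants: 6 pent-4-yn-1-amine; 7 benzyl chloroformate
Product: 8 benzyl pent-4-yn-1-ylcarbamate
Conditions: Na2CO3, THF–H2O, 0 °C to rt
Reagents that add atoms: benzyl chloroformate (7), O=C(Cl)OCc1ccccc1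
Why: Schotten–Baumann N-acylation of a primary amine by a chloroformate is reliable and leaves the terminal alkyne untouched.

Step 4
Reactants: 8 benzyl pent-4-yn-1-ylcarbamate; 9 pinacolborane
Product: 10 benzyl [(4E)-5-(4,4,5,5-tetramethyl-1,3,2-dioxaborolan-2-yl)pent-4-en-1-yl]carbamate
Conditions: Cp2Zr(H)Cl (10 mol %), Et3N (10 mol %), neat, 60 °C
Reagents that add atoms: pinacolborane (9), CC1(C)OBOC1(C)C
Why: Zirconocene hydride catalysed syn-hydroboration of a terminal alkyne with pinacolborane should place boron on the terminal carbon and give the (E)-alkenylboronate.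

Step 5
Reactants: 5 7-(benzyloxy)-5-hydroxy-6-iodo-4H-chromen-4-one; 10 benzyl [(4E)-5-(4,4,5,5-tetramethyl-1,3,2-dioxaborolan-2-yl)pent-4-en-1-yl]carbamate
Product: 11 benzyl [(4E)-5-[7-(benzyloxy)-5-hydroxy-4-oxo-4H-chromen-6-yl]pent-4-en-1-yl]carbamate
Conditions: Pd(OAc)2 (5 mol %), SPhos (10 mol %), K3PO4, toluene–H2O, 80 °C
Reagents that add atoms: alkenylboronate 10, CC1(C)OB(/C=C/CCCNC(=O)OCc2ccccc2)OC1(C)C
Why: Suzuki–Miyaura coupling of an aryl iodide with an alkenylboronate should proceed with the bulky biarylphosphine coping with the doubly ortho-substituted iodide, the free ortho phenol being tolerated as its phenoxide and the chromone carrying no stereocentre that base could harm.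

Step 6
Reactants: 11 benzyl [(4E)-5-[7-(benzyloxy)-5-hydroxy-4-oxo-4H-chromen-6-yl]pent-4-en-1-yl]carbamate
Product: 13 benzyl (2S)-2-[7-(benzyloxy)-5-hydroxy-4-oxo-4H-chromen-6-yl]piperidine-1-carboxylate, via ortho-quinone methide 12 (not isolated)
Conditions: (R)-TRIP N-triflylphosphoramide [BINOL-derived, 3,3'-bis(2,4,6-triisopropylphenyl)] (10 mol %), 5 Å MS, toluene (0.02 M), 0 °C to rt
Reagents that add atoms: none
Why: Proposed new method: the chiral acid is expected to protonate the electron-rich styrene of 11 at the alkene carbon remote from the ring while it hydrogen-bonds to the O5–H/C4=O pocket, giving ortho-quinone methide 12 (or its contact ion pair with the chiral anion), in which the alkene geometry is erased; the carbamate N–H, held by the same anion, then adds to the exocyclic methide carbon and forms the N–C2' bond with re-aromatisation of ring A. The closest known reaction types are chiral phosphoric acid and N-triflylphosphoramide catalysed conjugate additions to ortho-quinone methides generated in situ from ortho-hydroxystyrenes or ortho-hydroxybenzyl alcohols, and Brønsted acid catalysed intramolecular hydroamination of styrenes by carbamates and sulfonamides. The piperidine ring closes in a 6-exo-trig mode with respect to the exocyclic C=C of 12 (formally a Markovnikov 6-endo hydroamination of the styrene). The new C2' stereocentre is controlled by the chiral anion, which differentiates the two faces of the planar methide carbon, so that any E/Z mixture of 11 and both faces of 12 should be funnelled into the (S) product. The step needs N-attack instead of O-attack of the carbamate and ring closure instead of intermolecular Friedel–Crafts attack by C8 of a second molecule; the six-membered transition state (against an eight-membered one for O-attack) and high dilution should secure this, and since the benzylic position flanked by O5, O7 and para-O1 is the only stabilised cation, proton loss can only return the styrene. A strong acid can be used freely because 11 carries no acid-labile stereocentre, and the product carbamate is a much poorer leaving group than the protonated alkene is an electrophile, so the closure should stay under kinetic control at low temperature.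

Step 7
Reactants: 13 benzyl (2S)-2-[7-(benzyloxy)-5-hydroxy-4-oxo-4H-chromen-6-yl]piperidine-1-carboxylate; 14 4-(benzyloxy)phenylboronic acid
Product: 15 benzyl (2S)-2-[(2S)-7-(benzyloxy)-2-[4-(benzyloxy)phenyl]-5-hydroxy-4-oxo-3,4-dihydro-2H-chromen-6-yl]piperidine-1-carboxylate
Conditions: Pd(OCOCF3)2 (10 mol %), (R)-t-BuPyOx (12 mol %), NH4PF6 (30 mol %), H2O (5 equiv), ClCH2CH2Cl, 60 °C
Reagents that add atoms: 4-(benzyloxy)phenylboronic acid (14), OB(O)c1ccc(OCc2ccccc2)cc1
Why: Palladium–pyridinooxazoline catalysed asymmetric conjugate addition of an arylboronic acid to a chromone should set C2 under ligand control (aryl–palladium insertion into C2=C3 on the face left open by the tert-butyl oxazoline, then protonation of the palladium enolate by water), the (R)-ligand being expected to give 2S because the (S)-ligand is known to give (R)-flavanones, and the base-free, weakly acidic medium should leave C2' and the new C2 centre untouched.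

Step 8
Reactants: 15 benzyl (2S)-2-[(2S)-7-(benzyloxy)-2-[4-(benzyloxy)phenyl]-5-hydroxy-4-oxo-3,4-dihydro-2H-chromen-6-yl]piperidine-1-carboxylate; 16 formaldehyde
Product: 19 (2S)-5,7-dihydroxy-2-(4-hydroxyphenyl)-6-[(2S)-1-methylpiperidin-2-yl]-2,3-dihydro-4H-chromen-4-one, via secondary amine 17 (not isolated), via benzoxazine 18 (not isolated)
Conditions: H2 (1 atm), 10% Pd/C, AcOH (2 equiv), MeOH–THF, rt; then 37% aq. HCHO (1.1 equiv), H2 (1 atm), rt
Reagents that add atoms: formaldehyde (16), C=O
Why: Hydrogenolysis should cleave both O-benzyl ethers and the Cbz group to amine 17, whose condensation with one equivalent of formaldehyde is expected to be trapped by the neighbouring phenol as cyclic N,O-acetal 18 (which keeps the iminium away from the nucleophilic C8) and then reduced on the same catalyst to the N-methyl amine, a reductive amination that should leave both stereocentres untouched at room temperature.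

**Compound list**

1 | 5,7-dihydroxy-4H-chromen-4-one | O=c1ccoc2cc(O)cc(O)c12 | starting material
2 | benzyl bromide | BrCc1ccccc1 | starting material
3 | 7-(benzyloxy)-5-hydroxy-4H-chromen-4-one | O=c1ccoc2cc(OCc3ccccc3)cc(O)c12 | intermediate
4 | benzyltrimethylammonium dichloroiodate | C[N+](C)(C)Cc1ccccc1.Cl[I-]Cl | starting material
5 | 7-(benzyloxy)-5-hydroxy-6-iodo-4H-chromen-4-one | O=c1ccoc2cc(OCc3ccccc3)c(I)c(O)c12 | intermediate
6 | pent-4-yn-1-amine | C#CCCCN | starting material
7 | benzyl chloroformate | O=C(Cl)OCc1ccccc1 | starting material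
8 | benzyl pent-4-yn-1-ylcarbamate | C#CCCCNC(=O)OCc1ccccc1 | intermediate
9 | pinacolborane | CC1(C)OBOC1(C)C | starting material
10 | benzyl [(4E)-5-(4,4,5,5-tetramethyl-1,3,2-dioxaborolan-2-yl)pent-4-en-1-yl]carbamate | CC1(C)OB(/C=C/CCCNC(=O)OCc2ccccc2)OC1(C)C | intermediate
11 | benzyl [(4E)-5-[7-(benzyloxy)-5-hydroxy-4-oxo-4H-chromen-6-yl]pent-4-en-1-yl]carbamate | O=c1ccoc2cc(OCc3ccccc3)c(/C=C/CCCNC(=O)OCc3ccccc3)c(O)c12 | intermediate
12 | ortho-quinone methide tautomer of 11 (C5 ketone, exocyclic C6=CH–(CH2)4–NHCbz, alkene geometry undefined) | O=C1C=COC2=C1C(=O)C(=CCCCCNC(=O)OCc1ccccc1)C(OCc1ccccc1)=C2 | intermediate (not isolated)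
13 | benzyl (2S)-2-[7-(benzyloxy)-5-hydroxy-4-oxo-4H-chromen-6-yl]piperidine-1-carboxylate | O=c1ccoc2cc(OCc3ccccc3)c([C@@H]3CCCCN3C(=O)OCc3ccccc3)c(O)c12 | intermediate
14 | 4-(benzyloxy)phenylboronic acid | OB(O)c1ccc(OCc2ccccc2)cc1 | starting material
15 | benzyl (2S)-2-[(2S)-7-(benzyloxy)-2-[4-(benzyloxy)phenyl]-5-hydroxy-4-oxo-3,4-dihydro-2H-chromen-6-yl]piperidine-1-carboxylate | O=C(OCc1ccccc1)N1CCCC[C@H]1c1c(OCc3ccccc3)cc2c(c1O)C(=O)C[C@@H](c1ccc(OCc3ccccc3)cc1)O2 | intermediate
16 | formaldehyde | C=O | starting material
17 | (2S)-5,7-dihydroxy-2-(4-hydroxyphenyl)-6-[(2S)-piperidin-2-yl]-2,3-dihydro-4H-chromen-4-one | N1CCCC[C@H]1c1c(O)cc2c(c1O)C(=O)C[C@@H](c1ccc(O)cc1)O2 | intermediate (not isolated)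
18 | cyclic N,O-acetal of 17 in which one CH2 bridges the piperidine nitrogen and O7 (1,3-benzoxazine ring fused to ring A and to the piperidine; both stereocentres S) | C1Oc2cc3c(c(O)c2[C@@H]2CCCCN12)C(=O)C[C@@H](c2ccc(O)cc2)O3 | intermediate (not isolated)
19 | (2S)-5,7-dihydroxy-2-(4-hydroxyphenyl)-6-[(2S)-1-methylpiperidin-2-yl]-2,3-dihydro-4H-chromen-4-one | CN1CCCC[C@H]1c1c(O)cc2c(c1O)C(=O)C[C@@H](c1ccc(O)cc1)O2 | target

**Step count**

Total: 8 steps. Longest linear sequence: 6 steps (1, 2, 5, 6, 7, 8 from compound 1; the branch 3, 4 joins at step 5).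

**Steps most likely to fail**

Step 6. The chiral anion may not differentiate the two faces of the planar methide well enough, or turnover may stall because the basic pyranone carbonyl sequesters the acid. The fallback uses known chemistry only. Starting from 11, the ring is closed with an achiral strong acid (CF3SO3H, 5 mol %, toluene, rt; acid-catalysed Markovnikov hydroamination of a styrene by a carbamate). This should give 13 together with its enantiomer, benzyl (2R)-2-[7-(benzyloxy)-5-hydroxy-4-oxo-4H-chromen-6-yl]piperidine-1-carboxylate F5. The racemate is taken through step 7, where the ligand-set 2S centre turns the two enantiomers into diastereomers: 15 and benzyl (2R)-2-[(2S)-7-(benzyloxy)-2-[4-(benzyloxy)phenyl]-5-hydroxy-4-oxo-3,4-dihydro-2H-chromen-6-yl]piperidine-1-carboxylate F6. These are separated by chromatography or crystallisation, and the route is rejoined at 15.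

Step 2. The iodinating agent may attack C8 (para to the 5-OH) or C3 of the pyranone, or iodinate twice. The fallback fixes the regiochemistry by a sigmatropic shift and sets out from 3. O-Allylation of the chelated 5-OH (allyl bromide, K2CO3, DMF, 60 °C) gives 5-(allyloxy)-7-(benzyloxy)-4H-chromen-4-one F1. Aromatic Claisen rearrangement (N,N-diethylaniline, 190 °C) can deliver the allyl group only to C6, the single free ortho position of O5, and gives 6-allyl-7-(benzyloxy)-5-hydroxy-4H-chromen-4-one F2. Alkene migration into conjugation (RuClH(CO)(PPh3)3, toluene, 80 °C) gives 7-(benzyloxy)-5-hydroxy-6-[(E)-prop-1-en-1-yl]-4H-chromen-4-one F3. Cross-metathesis of F3 with benzyl pent-4-en-1-ylcarbamate F4 (made from pent-4-en-1-amine and 7 as in step 3), using second-generation Hoveyda–Grubbs catalyst in CH2Cl2 at 40 °C with loss of propene, gives 11, where the route is rejoined.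

Step 7. Migratory insertion may be slow or poorly face-selective because the chelated 5-hydroxy-4-oxo unit and the bulky, doubly flanked C6 substituent disturb binding to the cationic divalent palladium complex, so that protodeboronation of the electron-rich boronic acid takes over. The fallback changes the order of events so that C2 is set on the simplest chromone, and sets out from 3.
- Conjugate addition of 14 to 3 under the step 7 conditions gives (2S)-7-(benzyloxy)-2-[4-(benzyloxy)phenyl]-5-hydroxy-2,3-dihydro-4H-chromen-4-one F7.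
- Iodination with 4 as in step 2 gives (2S)-7-(benzyloxy)-2-[4-(benzyloxy)phenyl]-5-hydroxy-6-iodo-2,3-dihydro-4H-chromen-4-one F8.
- Suzuki–Miyaura coupling with 10 at room temperature (Pd(OAc)2, SPhos, K3PO4, THF–H2O; mild conditions chosen to spare the base-labile C2 centre) gives benzyl [(4E)-5-[(2S)-7-(benzyloxy)-2-[4-(benzyloxy)phenyl]-5-hydroxy-4-oxo-3,4-dihydro-2H-chromen-6-yl]pent-4-en-1-yl]carbamate F9.
- Acid-catalysed ring closure of F9 as in step 6 (a chiral phosphoric acid should suffice for the more electron-rich flavanone ring A; otherwise the achiral acid, then separation from F6) gives 15, where the route is rejoined.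

Further compounds

F1 | step 2 | 5-(allyloxy)-7-(benzyloxy)-4H-chromen-4-one | O=c1ccoc2cc(OCc3ccccc3)cc(OCC=C)c12
F2 | step 2 | 6-allyl-7-(benzyloxy)-5-hydroxy-4H-chromen-4-one | O=c1ccoc2cc(OCc3ccccc3)c(CC=C)c(O)c12
F3 | step 2 | 7-(benzyloxy)-5-hydroxy-6-[(E)-prop-1-en-1-yl]-4H-chromen-4-one | O=c1ccoc2cc(OCc3ccccc3)c(/C=C/C)c(O)c12
F4 | step 2 | benzyl pent-4-en-1-ylcarbamate | C=CCCCNC(=O)OCc1ccccc1
F5 | step 6 | benzyl (2R)-2-[7-(benzyloxy)-5-hydroxy-4-oxo-4H-chromen-6-yl]piperidine-1-carboxylate | O=c1ccoc2cc(OCc3ccccc3)c([C@H]3CCCCN3C(=O)OCc3ccccc3)c(O)c12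
F6 | step 6 | benzyl (2R)-2-[(2S)-7-(benzyloxy)-2-[4-(benzyloxy)phenyl]-5-hydroxy-4-oxo-3,4-dihydro-2H-chromen-6-yl]piperidine-1-carboxylate | O=C(OCc1ccccc1)N1CCCC[C@@H]1c1c(OCc3ccccc3)cc2c(c1O)C(=O)C[C@@H](c1ccc(OCc3ccccc3)cc1)O2
F7 | step 7 | (2S)-7-(benzyloxy)-2-[4-(benzyloxy)phenyl]-5-hydroxy-2,3-dihydro-4H-chromen-4-one | O=C1C[C@@H](c2ccc(OCc3ccccc3)cc2)Oc2cc(OCc3ccccc3)cc(O)c12
F8 | step 7 | (2S)-7-(benzyloxy)-2-[4-(benzyloxy)phenyl]-5-hydroxy-6-iodo-2,3-dihydro-4H-chromen-4-one | O=C1C[C@@H](c2ccc(OCc3ccccc3)cc2)Oc2cc(OCc3ccccc3)c(I)c(O)c12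
F9 | step 7 | benzyl [(4E)-5-[(2S)-7-(benzyloxy)-2-[4-(benzyloxy)phenyl]-5-hydroxy-4-oxo-3,4-dihydro-2H-chromen-6-yl]pent-4-en-1-yl]carbamate | O=C1C[C@@H](c2ccc(OCc3ccccc3)cc2)Oc2cc(OCc3ccccc3)c(/C=C/CCCNC(=O)OCc3ccccc3)c(O)c12
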